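**Remarks on the chemistry**

- The target is the (2S)-flavanone whose ring B side chain is an (R)-configured 3,3-dimethyloxirane. Both descriptors were derived from the SMILES and are used throughout.
- The structures of the key-step precursor 13 and product 15 were checked atom by atom and need no change. Three corrections are made to the chemistry around them:
  - an O-allylation step is needed before the Claisen rearrangement, and the carboxyl group is carried as an allyl ester so that it is freed without hydroxide;
  - titanium residues are removed before the catalytic acid is added, because a strict one-pot sequence would destroy the acid;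
  - the ring closure is more precisely a 6-(enolendo)-endo-trig process.
- TRIP is the chiral acid. Its sense of induction cannot be predicted for this substrate. The enantiomer that favours the (2S) series is chosen by trial.

## Structural features

The target 18 is a (2S)-flavanone: a phloroglucinol-type benzene ring (ring A) is fused through C4a–C8a to a dihydropyranone (ring C: O1, C2, C3, C4=O), and C2 carries a para-hydroxyphenyl ring (ring B). Ring A has hydroxyls at C5 (chelated to the C4 carbonyl) and C7 and a prenyl chain at C8 next to O1. Ring B has at C3' a prenyl chain oxidized to an (R)-trisubstituted epoxide, ortho to the 4'-hydroxyl. The two stereocentres, C2 and the epoxide CH, are six bonds apart across ring B, so neither can direct the other and each needs its own catalyst control. The fragile elements are: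

- the epoxide beside a free phenol (acid opens it, and the phenoxide attacks it in a 5-exo mode);
- the benzylic ether centre C2 (reversible opening to the 2'-hydroxychalcone under base or strong acid);
- the acid-sensitive prenyl olefin and the nucleophilic C6 of ring A.

The real difficulty is threefold: C2 has no neighbouring handle and epimerizes easily; two chemically alike C5 chains must end up different; and three phenols must be freed last without touching the epoxide or C2. The key step exploits the fact that O1, C2, C4, C4a and C8a of ring C are exactly the atoms of an acetal between a ring A salicylic acid (carboxyl carbon = C4, phenol oxygen = O1) and the ring B aldehyde (carbonyl carbon = C2). In that acetal, the 1,3-benzodioxin-4-one 13, the place of the C3 methylene is taken by the ring oxygen O3, so ring C results when O3 is exchanged for CH2. The para-oxygen of ring B, which makes C2 labile, is also what allows the acetal to ionize at C2 and the exchange to be stereoconvergent.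

## Logic of the disconnections

**18 to 17.** The three phenolic O–H bonds are traded for O–Si bonds. Silyl ethers are the only masks that tolerate a titanium methylidene, a Brønsted acid, a dioxirane and a ruthenium carbene and still leave under near-neutral conditions. The forward step must free the ring B phenol beside the epoxide without ever leaving a phenoxide, so the fluoride has to be buffered.

**17 to 16.** The C=C bond of the ring A chain is cut, leaving an allyl group. With allyl on ring A and prenyl on ring B the two chains differ in substitution, which is what allows only one to be epoxidized. The forward step is a cross-metathesis with 2-methyl-2-butene that must leave the epoxide alone.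

**16 to 15.** The two C–O bonds of the oxirane are cut, which removes the second stereocentre. The forward epoxidation must be reagent-controlled (C2 is too far away to help), must choose the trisubstituted olefin over the terminal one, and must not epimerize C2.

**15 to 13 (through 14).** C2–C3 and C3–C4 are cut and the C3 methylene is replaced by oxygen. This removes ring C and the C2 stereocentre in one operation and turns the problem into the making of an acetal. The forward step must methylenate a hindered lactone carbonyl, ionize the acetal at C2–O3 only, and return the enol carbon to one face of the cation under control of a chiral acid. Titanium residues must be removed before the acid is added.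

**13 to 11 and 4.** The acetal bonds O1–C2 and C2–O3 are cut, giving two aromatic fragments of similar size. The forward condensation produces an ionizable acylal and therefore has to run without water and without strong protic acid, through the bis(trimethylsilyl) derivative 12.

**11 back to 5 and 6.** The route runs through 10, 9, 8 and 7.

- In 11 the carboxyl O–H is traded for an O-allyl ester bond (10). Zerovalent palladium frees the acid without hydroxide, which would strip the aryl silyl ethers and struggle with a doubly ortho-substituted, electron-rich ester.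
- In 10 the ring C3–allyl bond is cut and reconnected to the neighbouring oxygen (9). Only one ortho position is open, so the [3,3] shift is regiochemically unambiguous and releases the very hydroxyl that becomes O1.
- 9 comes from 8 by O-allylation, 8 from 7 by silylation of the two hydroxyls not chelated to the ester, and 7 from 5 and 6 by carboxylate alkylation.
- The demands are regioselective bis-silylation (met by the ester chelate) and silyl ethers that survive 190 °C.

**4 to 3 to 1 and 2.** The O–Si bond and then the ring C3–prenyl bond are cut. Direct ortho C-prenylation of the phenoxide in water reaches 3 in one step. The forward step must favour C- over O-alkylation, which the aqueous medium promotes.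

## Other disconnections considered

**Alternative 1:** Carbonylative flavone annulation followed by asymmetric conjugate reduction.

- Cut: C4a–C4, C4–C3 and O1–C2 of the flavone A1, with C2–H and C3–H added afterwards.
- Forward key step: the iodophenol A2, carbon monoxide and the arylacetylene A3 would combine under PdCl2(PPh3)2 in diethylamine. Zerovalent palladium inserts into the C–I bond, CO insertion gives an acylpalladium species, coupling with the alkyne gives an ynone, and amine-assisted 6-endo oxa-Michael closure gives A1. Asymmetric 1,4-reduction of A1 (for example a CuH catalyst with a chiral bisphosphine) and desilylation would then lead to 18.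
- In favour: three components give the whole skeleton in one step, there is no labile acetal and no decarboxylation-prone acid, and the two C5 chains are differentiated simply by sitting on different fragments, so no metathesis detour is needed. On precedent for the ring-forming event this plan is the better one.
- Against, here:
  - the epoxide of A3 and the aryl silyl ethers would face a hot secondary amine (aminolysis, desilylation);
  - the iodide of A2 is flanked by two oxygen substituents, which slows oxidative addition and opens the way to 5-exo closure to an aurone;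
  - the late reduction must add hydride enantioselectively to an aryl-substituted, electron-rich β-carbon, and the resulting enolate can expel the ring oxygen and lose C2.
- Comparison:
  - Structure: both plans set C2 by catalyst control in a step without direct precedent, so they are equal on stereochemical risk. Here, however, C2 would be set with the epoxide already present, so any shortfall appears as diastereomers, whereas the chosen plan sets C2 first and can upgrade 15 before the second centre arrives.
  - Mechanism: palladium acyl chemistry versus ion-pair recombination; the ring closure is on firmer ground here.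
  - Step economy: about equal (a similar number of steps to A2 and A3, then three more).

**Alternative 2:** Three-component ortho-quinone methide cycloaddition.

- Cut: O1–C2 and C3–C4 of the cis-4-methoxyflavan A4.
- Forward key step: the salicylaldehyde A5 and trimethyl orthoformate would give, under a chiral acid, a 4-methoxy ortho-quinone methide. This would undergo an inverse-demand [4+2] cycloaddition with the styrene A6 to give A4, with the aryl group at C2 by polarity. Cleavage of the methyl ether and oxidation at C4 would then meet the chosen route at 15.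
- In favour: two fragments are joined directly; the aldehyde oxidation level on ring A avoids the ester unmasking and the sensitive acid 11, which is better than the chosen plan by one or two steps on that arm; and chiral acid control of ortho-quinone methide cycloadditions has closer asymmetric analogy than the chosen rearrangement, which is also a point in its favour.
- Against, here:
  - C4 arrives one oxidation level low, so a stereocentre is made and destroyed and two redox steps are added at a 5,7-dioxygenated benzylic position that ionizes very readily (elimination to the flav-3-ene);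
  - the prenyl olefin of A6 is a second electron-rich dienophile;
  - the para-silyloxystyrene is prone to cationic oligomerization under the acid needed to ionize the acetal.
- Comparison:
  - Structure: the same ring A and ring B pieces and the same C8 allyl device would be used.
  - Mechanism: both plans depend on a chiral phosphate controlling an O-aryl oxocarbenium-type species, so they are equal in principle. The alternative forms its bonds between two molecules (more convergent), whereas the chosen plan forms them within one molecule (no competition between two olefins, no regiochemical question).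
  - Step economy: about equal overall, because two steps are saved before and two added after the key step.

**Alternative 3:** Aryne annulation with a chiral β-hydroxy ester.

- Cut: C8a–O1 and C4a–C4 of the tris-allyl flavanone A7.
- Forward key step: CsF would release the aryne from the silylaryl triflate A8. The alkoxide of the β-hydroxy ester A9 would add to the aryne carbon remote from the neighbouring allyloxy group (the future C8a), and the resulting aryl anion would attack the ester carbonyl (6-exo-trig) with loss of methoxide to give A7. Removal of three allyl ethers with zerovalent palladium would give 18.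
- In favour: C2 would come from an established asymmetric reaction used to make A9, and the epoxide would also be in place before the union, so the stereochemistry rests on firmer ground than in the chosen plan. The final unmasking is fluoride-free and near neutral, which is better for the phenol–epoxide pair.
- Against, here:
  - the aryne is unsymmetrical, and the attacked carbon is flanked by the prenyl group, which also offers an intramolecular ene pathway;
  - the benzylic alkoxide of A9 can undergo retro-aldol cleavage or elimination to the cinnamate under basic fluoride;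
  - the flavanone formed can ring-open in the same medium and lose C2;
  - A8 is a hexasubstituted benzene that needs a long, regiocontrolled preparation.
- Comparison:
  - Structure: both stereocentres are carried into the key step, so any erosion shows as diastereomers.
  - Mechanism: anionic aryne chemistry under base versus a cationic ion pair under acid; the base-sensitive C2 centre favours the chosen plan.
  - Step economy: more convergent but clearly longer in total, so worse.

Key step: step 9

## Route

Step 1
Reactants: 1 4-hydroxybenzaldehyde; 2 prenyl bromide (1-bromo-3-methylbut-2-ene)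
Product: 3 4-hydroxy-3-(3-methylbut-2-enyl)benzaldehyde
Conditions: aq. KOH (1.1 equiv), 0 °C → rt
Reagents that add atoms: none
Why: Phenoxide C-alkylation: in water the phenoxide oxygen is hydrogen-bonded, so the allylic bromide is taken up at the ortho carbon (para is blocked by the formyl group); the O-prenyl ether and dialkylated material are the expected, separable by-products.

Step 2
Reactants: 3 4-hydroxy-3-(3-methylbut-2-enyl)benzaldehyde
Product: 4 3-(3-methylbut-2-enyl)-4-(triisopropylsilyloxy)benzaldehyde
Conditions: TIPSCl, imidazole, DMF, rt
Reagents that add atoms: triisopropylsilyl chloride, CC(C)[Si](Cl)(C(C)C)C(C)C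
Why: Standard imidazole-mediated O-silylation of a phenol; the bulky silyl ether is chosen to survive all later steps up to the last.

Step 3
Reactants: 5 2,4,6-trihydroxybenzoic acid; 6 allyl bromide (3-bromoprop-1-ene)
Product: 7 allyl 2,4,6-trihydroxybenzoate
Conditions: KHCO3 (1.1 equiv), DMF, rt
Reagents that add atoms: none
Why: Carboxylate O-alkylation (SN2): hydrogencarbonate deprotonates only the strongly acidic carboxyl group, so the bromide esterifies without etherifying the phenols.

Step 4
Reactants: 7 allyl 2,4,6-trihydroxybenzoate
Product: 8 allyl 2-hydroxy-4,6-bis(triisopropylsilyloxy)benzoate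
Conditions: TIPSCl (2.2 equiv), imidazole, DMF, 0 °C → rt
Reagents that add atoms: triisopropylsilyl chloride, CC(C)[Si](Cl)(C(C)C)C(C)C
Why: Regioselective silylation: the para hydroxyl and one ortho hydroxyl react, while the last hydroxyl is locked in a hydrogen bond to the ester carbonyl, is hindered, and should remain free.

Step 5
Reactants: 8 allyl 2-hydroxy-4,6-bis(triisopropylsilyloxy)benzoate; 6 allyl bromide
Product: 9 allyl 2-(allyloxy)-4,6-bis(triisopropylsilyloxy)benzoate
Conditions: K2CO3, acetone, 55 °C
Reagents that add atoms: none
Why: Williamson etherification of the chelated phenol; carbonate in acetone is mild enough for aryl triisopropylsilyl ethers.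

Step 6
Reactants: 9 allyl 2-(allyloxy)-4,6-bis(triisopropylsilyloxy)benzoate
Product: 10 allyl 3-allyl-2-hydroxy-4,6-bis(triisopropylsilyloxy)benzoate
Conditions: PhNEt2, 190 °C, sealed tube, argon
Reagents that add atoms: none
Why: Aromatic Claisen rearrangement ([3,3]): only one ortho position (C3) carries hydrogen, so rearomatization fixes the allyl group there and frees the hydroxyl that will become O1; the allyl ester is thermally inert.

Step 7
Reactants: 10 allyl 3-allyl-2-hydroxy-4,6-bis(triisopropylsilyloxy)benzoate
Product: 11 3-allyl-2-hydroxy-4,6-bis(triisopropylsilyloxy)benzoic acid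
Conditions: Pd(PPh3)4 (3 mol%), morpholine, THF, rt; cold aq. citric acid work-up
Reagents that add atoms: none
Why: Tsuji–Trost deallylation: zerovalent palladium ionizes the allyl ester to a π-allyl complex that morpholine intercepts, so the acid is freed without hydroxide; the C-allyl group and the silyl ethers do not react, and the acid is used promptly because electron-rich salicylic acids can lose CO2.

Step 8
Reactants: 11 3-allyl-2-hydroxy-4,6-bis(triisopropylsilyloxy)benzoic acid; 4 3-(3-methylbut-2-enyl)-4-(triisopropylsilyloxy)benzaldehyde
Product: 13 8-allyl-2-[3-(3-methylbut-2-enyl)-4-(triisopropylsilyloxy)phenyl]-5,7-bis(triisopropylsilyloxy)-4H-1,3-benzodioxin-4-one (racemic at C2), via trimethylsilyl 3-allyl-2-(trimethylsilyloxy)-4,6-bis(triisopropylsilyloxy)benzoate 12 (not isolated)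
Conditions: HN(SiMe3)2, CH2Cl2, rt, evaporate; then 4, TMSOTf (0.2 equiv), CH2Cl2, −78 °C; pyridine quench
Reagents that add atoms: hexamethyldisilazane, C[Si](C)(C)N[Si](C)(C)C (supplies the trimethylsilyl groups of 12; none of its atoms remain in 13)
Why: Silyl-transfer acetalization as used for 1,3-dioxan-4-ones from β-hydroxy acids: TMSOTf activates the aldehyde, the silyl ether and silyl ester oxygens add in turn, and hexamethyldisiloxane leaves, so no water is formed and the ionizable acylal is made at −78 °C. The acetal carbon is formed racemic, which is of no consequence.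

Step 9
Reactants: 13 8-allyl-2-[3-(3-methylbut-2-enyl)-4-(triisopropylsilyloxy)phenyl]-5,7-bis(triisopropylsilyloxy)-4H-1,3-benzodioxin-4-one
Product: 15 (2S)-8-allyl-2-[3-(3-methylbut-2-enyl)-4-(triisopropylsilyloxy)phenyl]-5,7-bis(triisopropylsilyloxy)chroman-4-one, via 4-methylene enol acetal 14 (not isolated)
Conditions: Cp2TiMe2 (2.5 equiv), toluene, 65 °C, dark; hexane, filtration through basic Al2O3; then TRIP (10 mol%, the enantiomer that delivers 2S), 4 Å MS, toluene, −40 → 0 °C
Reagents that add atoms: dimethyltitanocene (Cp2TiMe2), C[Ti](C)(C1C=CC=C1)C1C=CC=C1 (supplies the C3 methylene)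
Why: Proposed new method: Cp2TiMe2 loses methane at 65 °C to give Cp2Ti=CH2, which adds [2+2] to the lactone carbonyl of 13 and cycloreverts to the enol acetal 14 and titanocene oxide; the chiral phosphoric acid then ionizes the C2–O3 acetal bond (directly, or after protonation of the exocyclic methylene and fragmentation, both channels converging) to a contact ion pair of the O-aryl oxocarbenium ion at C2, stabilized by the para-silyloxy ring B, and the phosphate-bound enol of the ring A aryl methyl ketone. The enol carbon, the future C3, attacks C2 in a 6-(enolendo)-endo-trig closure through a chair-like transition state with ring B pseudo-equatorial, which forms C2–C3 and ring C while the former O3 becomes the C4 carbonyl oxygen. The closest known reaction types are the Petasis–Ferrier rearrangement of 1,3-dioxan-4-ones to tetrahydropyran-4-ones (Cp2TiMe2, then Me2AlCl) and chiral phosphoric acid-catalysed aza-Petasis–Ferrier rearrangements; neither covers a benzo-fused acetal or enantiocontrol at an oxocarbenium carbon. C2 is the only new stereocentre: ionization makes it planar, so both enantiomers of 13 funnel into one ion pair, and the face of C2 is chosen by the chiral phosphate, which is hydrogen-bonded to the enol OH and ion-paired with the cation inside the pocket of its 3,3'-aryl groups. The step needs C2–O3 ionization without hydrolysis (dry medium, sieves), C–C not C–O recombination (O-return only regenerates 14, C–C bond formation is irreversible), capture by the tethered enol and not by ring A (C6 is screened by two flanking triisopropylsilyloxy groups), and no reaction of the allyl and prenyl olefins (weak acid, low temperature). Titanium residues are filtered off first because residual Ti–CH3 bonds would protonolyse the catalytic acid.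

Step 10
Reactants: 15 (2S)-8-allyl-2-[3-(3-methylbut-2-enyl)-4-(triisopropylsilyloxy)phenyl]-5,7-bis(triisopropylsilyloxy)chroman-4-one
Product: 16 (2S)-8-allyl-2-[3-{[(2R)-3,3-dimethyloxiran-2-yl]methyl}-4-(triisopropylsilyloxy)phenyl]-5,7-bis(triisopropylsilyloxy)chroman-4-one
Conditions: D-fructose-derived Shi ketone (0.3 equiv), KHSO5 (as Oxone), K2CO3, Bu4NHSO4, MeCN–CH2(OMe)2–aq. Na2B4O7/Na2EDTA, pH 10.5, 0 °C
Reagents that add atoms: potassium peroxymonosulfate, [K+].[O-]S(=O)(=O)OO
Why: Shi epoxidation: the chiral dioxirane formed from the D-fructose-derived ketone transfers oxygen through a spiro transition state to the face of the 2-methylalk-2-ene that gives the (R)-oxirane, under pure catalyst control since C2 is remote. The electrophilic dioxirane selects the trisubstituted prenyl olefin over the monosubstituted allyl group.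

Step 11
Reactants: 16 (2S)-8-allyl-2-[3-{[(2R)-3,3-dimethyloxiran-2-yl]methyl}-4-(triisopropylsilyloxy)phenyl]-5,7-bis(triisopropylsilyloxy)chroman-4-one
Product: 17 (2S)-2-[3-{[(2R)-3,3-dimethyloxiran-2-yl]methyl}-4-(triisopropylsilyloxy)phenyl]-8-(3-methylbut-2-enyl)-5,7-bis(triisopropylsilyloxy)chroman-4-one
Conditions: 2-methyl-2-butene (excess), second-generation Grubbs catalyst RuCl2(=CHPh)(PCy3)(H2IMes) (5 mol%), CH2Cl2, 40 °C, sealed
Reagents that add atoms: 2-methyl-2-butene, CC=C(C)C
Why: Olefin cross-metathesis of a terminal allyl arene with excess 2-methyl-2-butene, an established way to turn allyl into prenyl with loss of propene; the epoxide, ketone and silyl ethers are spectators for the ruthenium carbene.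

Step 12
Reactants: 17 (2S)-2-[3-{[(2R)-3,3-dimethyloxiran-2-yl]methyl}-4-(triisopropylsilyloxy)phenyl]-8-(3-methylbut-2-enyl)-5,7-bis(triisopropylsilyloxy)chroman-4-one
Product: 18 (2S)-2-[3-{[(2R)-3,3-dimethyloxiran-2-yl]methyl}-4-hydroxyphenyl]-5,7-dihydroxy-8-(3-methylbut-2-enyl)chroman-4-one
Conditions: TBAF/AcOH (1:1, 4 equiv), THF, 0 °C
Reagents that add atoms: none
Why: Fluoride-induced cleavage of the three aryl Si–O bonds; acetic acid protonates each phenoxide as it forms, which suppresses both 5-exo opening of the epoxide by the neighbouring ring B phenoxide and retro-oxa-Michael epimerization at C2.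

## Compound list

1 | 4-hydroxybenzaldehyde | O=Cc1ccc(O)cc1 | starting material
2 | prenyl bromide (1-bromo-3-methylbut-2-ene) | CC(C)=CCBr | starting material
3 | 4-hydroxy-3-(3-methylbut-2-enyl)benzaldehyde | CC(C)=CCc1cc(C=O)ccc1O | intermediate
4 | 3-(3-methylbut-2-enyl)-4-(triisopropylsilyloxy)benzaldehyde | CC(C)=CCc1cc(C=O)ccc1O[Si](C(C)C)(C(C)C)C(C)C | intermediate
5 | 2,4,6-trihydroxybenzoic acid | OC(=O)c1c(O)cc(O)cc1O | starting material
6 | allyl bromide (3-bromoprop-1-ene) | C=CCBr | starting material
7 | allyl 2,4,6-trihydroxybenzoate | C=CCOC(=O)c1c(O)cc(O)cc1O | intermediate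
8 | allyl 2-hydroxy-4,6-bis(triisopropylsilyloxy)benzoate | C=CCOC(=O)c1c(O)cc(O[Si](C(C)C)(C(C)C)C(C)C)cc1O[Si](C(C)C)(C(C)C)C(C)C | intermediate
9 | allyl 2-(allyloxy)-4,6-bis(triisopropylsilyloxy)benzoate | C=CCOC(=O)c1c(OCC=C)cc(O[Si](C(C)C)(C(C)C)C(C)C)cc1O[Si](C(C)C)(C(C)C)C(C)C | intermediate
10 | allyl 3-allyl-2-hydroxy-4,6-bis(triisopropylsilyloxy)benzoate | C=CCOC(=O)c1c(O)c(CC=C)c(O[Si](C(C)C)(C(C)C)C(C)C)cc1O[Si](C(C)C)(C(C)C)C(C)C | intermediate
11 | 3-allyl-2-hydroxy-4,6-bis(triisopropylsilyloxy)benzoic acid | OC(=O)c1c(O)c(CC=C)c(O[Si](C(C)C)(C(C)C)C(C)C)cc1O[Si](C(C)C)(C(C)C)C(C)C | intermediate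
12 | trimethylsilyl 3-allyl-2-(trimethylsilyloxy)-4,6-bis(triisopropylsilyloxy)benzoate (not isolated) | C[Si](C)(C)OC(=O)c1c(O[Si](C)(C)C)c(CC=C)c(O[Si](C(C)C)(C(C)C)C(C)C)cc1O[Si](C(C)C)(C(C)C)C(C)C | intermediate
13 | 8-allyl-2-[3-(3-methylbut-2-enyl)-4-(triisopropylsilyloxy)phenyl]-5,7-bis(triisopropylsilyloxy)-4H-1,3-benzodioxin-4-one, racemic at C2 | C=CCc1c(O[Si](C(C)C)(C(C)C)C(C)C)cc(O[Si](C(C)C)(C(C)C)C(C)C)c2c1OC(c1ccc(O[Si](C(C)C)(C(C)C)C(C)C)c(CC=C(C)C)c1)OC2=O | intermediate
14 | 8-allyl-4-methylene-2-[3-(3-methylbut-2-enyl)-4-(triisopropylsilyloxy)phenyl]-5,7-bis(triisopropylsilyloxy)-4H-1,3-benzodioxine, racemic (not isolated) | C=CCc1c(O[Si](C(C)C)(C(C)C)C(C)C)cc(O[Si](C(C)C)(C(C)C)C(C)C)c2c1OC(c1ccc(O[Si](C(C)C)(C(C)C)C(C)C)c(CC=C(C)C)c1)OC2=C | intermediate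
15 | (2S)-8-allyl-2-[3-(3-methylbut-2-enyl)-4-(triisopropylsilyloxy)phenyl]-5,7-bis(triisopropylsilyloxy)chroman-4-one | C=CCc1c(O[Si](C(C)C)(C(C)C)C(C)C)cc(O[Si](C(C)C)(C(C)C)C(C)C)c2c1O[C@H](c1ccc(O[Si](C(C)C)(C(C)C)C(C)C)c(CC=C(C)C)c1)CC2=O | intermediate
16 | (2S)-8-allyl-2-[3-{[(2R)-3,3-dimethyloxiran-2-yl]methyl}-4-(triisopropylsilyloxy)phenyl]-5,7-bis(triisopropylsilyloxy)chroman-4-one | C=CCc1c(O[Si](C(C)C)(C(C)C)C(C)C)cc(O[Si](C(C)C)(C(C)C)C(C)C)c2c1O[C@H](c1ccc(O[Si](C(C)C)(C(C)C)C(C)C)c(C[C@H]3OC3(C)C)c1)CC2=O | intermediate
17 | (2S)-2-[3-{[(2R)-3,3-dimethyloxiran-2-yl]methyl}-4-(triisopropylsilyloxy)phenyl]-8-(3-methylbut-2-enyl)-5,7-bis(triisopropylsilyloxy)chroman-4-one | CC(C)=CCc1c(O[Si](C(C)C)(C(C)C)C(C)C)cc(O[Si](C(C)C)(C(C)C)C(C)C)c2c1O[C@H](c1ccc(O[Si](C(C)C)(C(C)C)C(C)C)c(C[C@H]3OC3(C)C)c1)CC2=O | intermediate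
18 | (2S)-2-[3-{[(2R)-3,3-dimethyloxiran-2-yl]methyl}-4-hydroxyphenyl]-5,7-dihydroxy-8-(3-methylbut-2-enyl)chroman-4-one | CC(C)=CCc1c(O)cc(O)c2c1O[C@H](c1ccc(O)c(C[C@H]3OC3(C)C)c1)CC2=O | target

## Step count and least certain steps

Total: 12 steps. Longest linear sequence: 10 steps (from 5 through steps 3 to 12); the ring B arm (steps 1 and 2) joins at step 8.

**Step 9 (key step, the proposed new method).** Three processes are the most likely to fail:

- slow methylenation of a lactone carbonyl that is electron-rich and crowded by the peri silyloxy group;
- diversion of 14 by C-protonation and hydrolysis to the methyl ketone and the aldehyde;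
- above all, poor facial selectivity in the recombination of the ion pair, because the catalyst has to bind the enol next to a bulky silyloxy group and the cation offers no hydrogen-bond donor. A racemic background path and acid-mediated ring opening of the product would erode selectivity further.

Fallback, known chemistry only, from 11 back to 15. The acid 11 would be treated with MeLi (3.3 equiv, THF, 0 °C) to give the methyl ketone 1-[3-allyl-2-hydroxy-4,6-bis(triisopropylsilyloxy)phenyl]ethan-1-one F1. Amine-mediated aldol condensation and oxa-Michael closure of F1 with 4 (pyrrolidine, EtOH, 50 °C) should give the racemic flavanone rac-8-allyl-2-[3-(3-methylbut-2-enyl)-4-(triisopropylsilyloxy)phenyl]-5,7-bis(triisopropylsilyloxy)chroman-4-one F2. Kinetic resolution of F2 by asymmetric transfer hydrogenation (RuCl(p-cymene)[TsDPEN] of the enantiomeric series that reduces the (2R) ketone faster, HCO2H/Et3N) would leave 15 and convert the unwanted enantiomer into the cis-alcohol (2R,4R)-8-allyl-2-[3-(3-methylbut-2-enyl)-4-(triisopropylsilyloxy)phenyl]-5,7-bis(triisopropylsilyloxy)chroman-4-ol F3, which is separated. At most half of the material is kept. If only the enantioselectivity of step 9 fails, racemic material from an achiral Lewis acid (Me2AlCl) would enter the same resolution as F2.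

**Step 8.** The doubly ortho-substituted silyl ether and ester of 12 may be slow to condense, and the product is an ionizable acylal of an electron-rich aldehyde. Decomposition by ionization on silica, Friedel–Crafts capture of the benzylic cation, and loss of CO2 from 11 before it reacts are the likely failures.

Fallback from 4 and 11 back to 13. Aldehyde 4 would be converted with HC(OMe)3 and pyridinium p-toluenesulfonate into the dimethyl acetal 4-(dimethoxymethyl)-2-(3-methylbut-2-enyl)phenyl triisopropylsilyl ether F4. Acetal exchange of F4 with the free acid 11 (pyridinium p-toluenesulfonate, benzene, 5 Å sieves to take up methanol) would then give 13 without a silyl triflate and without the silylation of 11.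

**Step 10.** At pH 10.5 the flavanone can open to the chalcone by enolization and β-elimination and reclose, which would erode C2, and the silyl ethers activated by the ketone can be lost. Over-oxidation of the allyl group is less likely.

Fallback from 15 back to 16. Ketone 15 would be reduced with NaBH4 (MeOH–THF, 0 °C) to the cis-alcohol (2S,4S)-8-allyl-2-[3-(3-methylbut-2-enyl)-4-(triisopropylsilyloxy)phenyl]-5,7-bis(triisopropylsilyloxy)chroman-4-ol F5, which cannot ring-open by elimination and whose silyl ethers are no longer activated. Shi epoxidation under the same conditions would give (2S,4S)-8-allyl-2-[3-{[(2R)-3,3-dimethyloxiran-2-yl]methyl}-4-(triisopropylsilyloxy)phenyl]-5,7-bis(triisopropylsilyloxy)chroman-4-ol F6. Oxidation with Dess–Martin periodinane (NaHCO3, CH2Cl2) would return the ketone 16.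

**Step 12.** If buffering is imperfect, a transient ring B phenoxide opens the neighbouring epoxide (5-exo, to a dihydrobenzofuran) or C2 epimerizes. The hindered ring B silyl ether may also cleave slowly, which invites longer exposure.

Fallback from 15 to 18, without fluoride in the presence of the epoxide. 15 would be desilylated (TBAF/AcOH) before any epoxide exists, giving (2S)-8-allyl-5,7-dihydroxy-2-[4-hydroxy-3-(3-methylbut-2-enyl)phenyl]chroman-4-one F7. Acetylation (Ac2O, pyridine) would give the triacetate (2S)-8-allyl-2-[4-acetoxy-3-(3-methylbut-2-enyl)phenyl]-4-oxochroman-5,7-diyl diacetate F8. Shi epoxidation at pH 8 with a stoichiometric amount of the ketone, where aryl acetates survive, would give (2S)-8-allyl-2-[4-acetoxy-3-{[(2R)-3,3-dimethyloxiran-2-yl]methyl}phenyl]-4-oxochroman-5,7-diyl diacetate F9. Cross-metathesis as in step 11 would give (2S)-2-[4-acetoxy-3-{[(2R)-3,3-dimethyloxiran-2-yl]methyl}phenyl]-8-(3-methylbut-2-enyl)-4-oxochroman-5,7-diyl diacetate F10. Neutral deacetylation with NH4OAc in aqueous methanol would then give 18. This costs two more steps.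

**Step 6.** Competing migration of the allyl group to the ester-bearing carbon, followed by loss of the ester or onward para migration, and thermal degradation at 190 °C are the risks.

Fallback from 7 back to 10, avoiding the sigmatropic step. Direct C-allylation of the phloroglucinol ring of 7 with 6 in aqueous KOH would give allyl 3-allyl-2,4,6-trihydroxybenzoate F11. Bis-silylation (TIPSCl, imidazole) is expected to take the para hydroxyl and the less hindered ortho hydroxyl, leaving the chelated hydroxyl beside the allyl group free and so giving 10. This also saves one step but depends on two selectivities.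

## Further compounds

F1 | step 9 | 1-[3-allyl-2-hydroxy-4,6-bis(triisopropylsilyloxy)phenyl]ethan-1-one | CC(=O)c1c(O)c(CC=C)c(O[Si](C(C)C)(C(C)C)C(C)C)cc1O[Si](C(C)C)(C(C)C)C(C)C
F2 | step 9 | rac-8-allyl-2-[3-(3-methylbut-2-enyl)-4-(triisopropylsilyloxy)phenyl]-5,7-bis(triisopropylsilyloxy)chroman-4-one | C=CCc1c(O[Si](C(C)C)(C(C)C)C(C)C)cc(O[Si](C(C)C)(C(C)C)C(C)C)c2c1OC(c1ccc(O[Si](C(C)C)(C(C)C)C(C)C)c(CC=C(C)C)c1)CC2=O
F3 | step 9 | (2R,4R)-8-allyl-2-[3-(3-methylbut-2-enyl)-4-(triisopropylsilyloxy)phenyl]-5,7-bis(triisopropylsilyloxy)chroman-4-ol | C=CCc1c(O[Si](C(C)C)(C(C)C)C(C)C)cc(O[Si](C(C)C)(C(C)C)C(C)C)c2c1O[C@@H](c1ccc(O[Si](C(C)C)(C(C)C)C(C)C)c(CC=C(C)C)c1)C[C@H]2O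
F4 | step 8 | 4-(dimethoxymethyl)-2-(3-methylbut-2-enyl)phenyl triisopropylsilyl ether | COC(OC)c1ccc(O[Si](C(C)C)(C(C)C)C(C)C)c(CC=C(C)C)c1
F5 | step 10 | (2S,4S)-8-allyl-2-[3-(3-methylbut-2-enyl)-4-(triisopropylsilyloxy)phenyl]-5,7-bis(triisopropylsilyloxy)chroman-4-ol | C=CCc1c(O[Si](C(C)C)(C(C)C)C(C)C)cc(O[Si](C(C)C)(C(C)C)C(C)C)c2c1O[C@H](c1ccc(O[Si](C(C)C)(C(C)C)C(C)C)c(CC=C(C)C)c1)C[C@@H]2O
F6 | step 10 | (2S,4S)-8-allyl-2-[3-{[(2R)-3,3-dimethyloxiran-2-yl]methyl}-4-(triisopropylsilyloxy)phenyl]-5,7-bis(triisopropylsilyloxy)chroman-4-ol | C=CCc1c(O[Si](C(C)C)(C(C)C)C(C)C)cc(O[Si](C(C)C)(C(C)C)C(C)C)c2c1O[C@H](c1ccc(O[Si](C(C)C)(C(C)C)C(C)C)c(C[C@H]3OC3(C)C)c1)C[C@@H]2O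
F7 | step 12 | (2S)-8-allyl-5,7-dihydroxy-2-[4-hydroxy-3-(3-methylbut-2-enyl)phenyl]chroman-4-one | C=CCc1c(O)cc(O)c2c1O[C@H](c1ccc(O)c(CC=C(C)C)c1)CC2=O
F8 | step 12 | (2S)-8-allyl-2-[4-acetoxy-3-(3-methylbut-2-enyl)phenyl]-4-oxochroman-5,7-diyl diacetate | C=CCc1c(OC(C)=O)cc(OC(C)=O)c2c1O[C@H](c1ccc(OC(C)=O)c(CC=C(C)C)c1)CC2=O
F9 | step 12 | (2S)-8-allyl-2-[4-acetoxy-3-{[(2R)-3,3-dimethyloxiran-2-yl]methyl}phenyl]-4-oxochroman-5,7-diyl diacetate | C=CCc1c(OC(C)=O)cc(OC(C)=O)c2c1O[C@H](c1ccc(OC(C)=O)c(C[C@H]3OC3(C)C)c1)CC2=O
F10 | step 12 | (2S)-2-[4-acetoxy-3-{[(2R)-3,3-dimethyloxiran-2-yl]methyl}phenyl]-8-(3-methylbut-2-enyl)-4-oxochroman-5,7-diyl diacetate | CC(C)=CCc1c(OC(C)=O)cc(OC(C)=O)c2c1O[C@H](c1ccc(OC(C)=O)c(C[C@H]3OC3(C)C)c1)CC2=O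
F11 | step 6 | allyl 3-allyl-2,4,6-trihydroxybenzoate | C=CCOC(=O)c1c(O)cc(O)c(CC=C)c1O
A1 | alternative 1 | 5,7-bis(tert-butyldimethylsilyloxy)-2-[4-(tert-butyldimethylsilyloxy)-3-{[(2R)-3,3-dimethyloxiran-2-yl]methyl}phenyl]-8-(3-methylbut-2-enyl)-4H-chromen-4-one | CC(C)=CCc1c(O[Si](C)(C)C(C)(C)C)cc(O[Si](C)(C)C(C)(C)C)c2c1OC(c1ccc(O[Si](C)(C)C(C)(C)C)c(C[C@H]3OC3(C)C)c1)=CC2=O
A2 | alternative 1 | 3,5-bis(tert-butyldimethylsilyloxy)-2-iodo-6-(3-methylbut-2-enyl)phenol | Oc1c(I)c(O[Si](C)(C)C(C)(C)C)cc(O[Si](C)(C)C(C)(C)C)c1CC=C(C)C
A3 | alternative 1 | tert-butyl{2-[((2R)-3,3-dimethyloxiran-2-yl)methyl]-4-ethynylphenoxy}dimethylsilane | C#Cc1ccc(O[Si](C)(C)C(C)(C)C)c(C[C@H]2OC2(C)C)c1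
A4 | alternative 2 | (2S,4S)-8-allyl-4-methoxy-2-[3-(3-methylbut-2-enyl)-4-(triisopropylsilyloxy)phenyl]-5,7-bis(triisopropylsilyloxy)chromane (2,4-cis) | C=CCc1c(O[Si](C(C)C)(C(C)C)C(C)C)cc(O[Si](C(C)C)(C(C)C)C(C)C)c2c1O[C@H](c1ccc(O[Si](C(C)C)(C(C)C)C(C)C)c(CC=C(C)C)c1)C[C@@H]2OC
A5 | alternative 2 | 3-allyl-2-hydroxy-4,6-bis(triisopropylsilyloxy)benzaldehyde | C=CCc1c(O)c(C=O)c(O[Si](C(C)C)(C(C)C)C(C)C)cc1O[Si](C(C)C)(C(C)C)C(C)C
A6 | alternative 2 | triisopropyl[2-(3-methylbut-2-enyl)-4-vinylphenoxy]silane | C=Cc1ccc(O[Si](C(C)C)(C(C)C)C(C)C)c(CC=C(C)C)c1
A7 | alternative 3 | (2S)-5,7-bis(allyloxy)-2-[4-(allyloxy)-3-{[(2R)-3,3-dimethyloxiran-2-yl]methyl}phenyl]-8-(3-methylbut-2-enyl)chroman-4-one | CC(C)=CCc1c(OCC=C)cc(OCC=C)c2c1O[C@H](c1ccc(OCC=C)c(C[C@H]3OC3(C)C)c1)CC2=O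
A8 | alternative 3 | 3,5-bis(allyloxy)-2-(3-methylbut-2-enyl)-6-(trimethylsilyl)phenyl trifluoromethanesulfonate | C=CCOc1cc(OCC=C)c([Si](C)(C)C)c(OS(=O)(=O)C(F)(F)F)c1CC=C(C)C
A9 | alternative 3 | methyl (3S)-3-[4-(allyloxy)-3-{[(2R)-3,3-dimethyloxiran-2-yl]methyl}phenyl]-3-hydroxypropanoate | O[C@H](c1ccc(OCC=C)c(C[C@H]2OC2(C)C)c1)CC(=O)OC
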